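**Plan**

Labels: ring B = C1 (CH–aryl), C2 (CH–CH2OH), C3 (C–CHO), C4 (=CH), C4a, C8a; ring A = the benzo ring (C5 H, C6 OMe, C7 OH, C8 OMe); ring C = the 4-hydroxy-3,5-dimethoxyphenyl group on C1.
Retrosynthesis: cut C2–C3 of ring B first, then C1–C8a (aryl metal plus epoxy alcohol), then C4=C3 (Wittig) and the oxirane oxygen (Sharpless); both halves go back to syringaldehyde.
Forward: the ring C epoxy alcohol 5 and the ring A aryl bromide 8 (carrying the masked C4=C3–CHO chain) are joined at C1–C8a, the diol is closed to a terminal oxirane, the acetal and silyl groups are removed, and ring B, the only ring made, is closed last on the unprotected compound.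
Enabling feature: O7–H of ring A is para to C4a and conjugated through C4=C3 with the formyl group, so the ring A phenoxide is a phenylogous enolate whose α-carbon is C3; the C2–CH2OH unit is the trace of an oxirane opened at C2.
Stereochemistry: both centres come from the (2S,3S)-epoxy alcohol made with L-(+)-diethyl tartrate; inversion at C1 (aryl opening) and inversion at C2 (ring closure) should give the trans (1S,2R) target in these labels.

Key step: step 12

Remark on the chemistry: the ring A phenol of 15, being conjugated with the enal (a vinylogous acid), is taken to be the more acidic of the two phenols.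

**Route**

Step 1
Reactants: 1 syringaldehyde (4-hydroxy-3,5-dimethoxybenzaldehyde)
Product: 2 3,5-dimethoxy-4-(triisopropylsilyloxy)benzaldehyde
Conditions: i-Pr3SiCl, imidazole, DMAP (cat.), DMF, rt to 40 °C
Reagents that add atoms: triisopropylsilyl chloride, CC(C)[Si](Cl)(C(C)C)C(C)C
Why: Silyl ether formation masks the acidic phenol for the organometallic steps and can be undone by fluoride at the end.

Step 2
Reactants: 2 3,5-dimethoxy-4-(triisopropylsilyloxy)benzaldehyde
Product: 3 ethyl (E)-3-[3,5-dimethoxy-4-(triisopropylsilyloxy)phenyl]prop-2-enoate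
Conditions: Ph3P=CHCO2Et, toluene, 80 °C
Reagents that add atoms: ethyl (triphenylphosphoranylidene)acetate, CCOC(=O)C=P(c1ccccc1)(c1ccccc1)c1ccccc1
Why: Wittig olefination with a stabilised ylide should give the (E)-cinnamate, which cannot react further with the ylide.

Step 3
Reactants: 3 ethyl (E)-3-[3,5-dimethoxy-4-(triisopropylsilyloxy)phenyl]prop-2-enoate
Product: 4 (E)-3-[3,5-dimethoxy-4-(triisopropylsilyloxy)phenyl]prop-2-en-1-ol
Conditions: i-Bu2AlH (2.2 equiv), CH2Cl2, −78 °C; aq potassium sodium tartrate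
Reagents that add atoms: none
Why: 1,2-Reduction of the unsaturated ester by i-Bu2AlH at low temperature should give the (E)-allylic alcohol needed for the directed epoxidation, the aryl silyl ether being inert.

Step 4
Reactants: 4 (E)-3-[3,5-dimethoxy-4-(triisopropylsilyloxy)phenyl]prop-2-en-1-ol
Product: 5 [(2S,3S)-3-[3,5-dimethoxy-4-(triisopropylsilyloxy)phenyl]oxiran-2-yl]methanol
Conditions: Ti(OiPr)4 (10 mol %), L-(+)-diethyl tartrate (12 mol %), t-BuOOH, 4 Å molecular sieves, CH2Cl2, −20 °C
Reagents that add atoms: tert-butyl hydroperoxide, CC(C)(C)OO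
Why: Sharpless asymmetric epoxidation of the E-allylic alcohol with L-(+)-diethyl tartrate should give the (2S,3S)-epoxy alcohol, which carries the configuration of both future centres, C1 (after inversion) and C2.

Step 5
Reactants: 2 3,5-dimethoxy-4-(triisopropylsilyloxy)benzaldehyde
Product: 6 2-bromo-3,5-dimethoxy-4-(triisopropylsilyloxy)benzaldehyde
Conditions: N-bromosuccinimide (1.05 equiv), MeCN, rt, dark
Reagents that add atoms: N-bromosuccinimide, O=C1CCC(=O)N1Br
Why: Electrophilic aromatic bromination at one of the two equivalent free positions (ortho and para to the methoxy groups) places the handle for the C1–C8a bond next to the formyl carbon that becomes C4.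

Step 6
Reactants: 6 2-bromo-3,5-dimethoxy-4-(triisopropylsilyloxy)benzaldehyde
Product: 7 (E)-3-[2-bromo-3,5-dimethoxy-4-(triisopropylsilyloxy)phenyl]prop-2-enal
Conditions: Ph3P=CHCHO (1.3 equiv), toluene, 90 °C
Reagents that add atoms: (triphenylphosphoranylidene)acetaldehyde, O=CC=P(c1ccccc1)(c1ccccc1)c1ccccc1
Why: Wittig olefination with the formyl-stabilised ylide should extend the aldehyde by two carbons to the (E)-enal, the C4=C3–CHO unit of the target.

Step 7
Reactants: 7 (E)-3-[2-bromo-3,5-dimethoxy-4-(triisopropylsilyloxy)phenyl]prop-2-enal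
Product: 8 [3-bromo-4-[(E)-3,3-dimethoxyprop-1-enyl]-2,6-dimethoxyphenoxy]triisopropylsilane (the dimethyl acetal of 7)
Conditions: HC(OMe)3, PPTS (5 mol %), MeOH, rt; Et3N quench
Reagents that add atoms: trimethyl orthoformate, COC(OC)OC
Why: Acid-catalysed acetal formation with the orthoformate as water scavenger masks the enal against the organolithium of step 8 and against oxa-Michael addition of the C2 alkoxide in step 9.

Step 8
Reactants: 8 [3-bromo-4-[(E)-3,3-dimethoxyprop-1-enyl]-2,6-dimethoxyphenoxy]triisopropylsilane (1.5 equiv); 5 [(2S,3S)-3-[3,5-dimethoxy-4-(triisopropylsilyloxy)phenyl]oxiran-2-yl]methanol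
Product: 12 (2R,3S)-3-[6-[(E)-3,3-dimethoxyprop-1-enyl]-2,4-dimethoxy-3-(triisopropylsilyloxy)phenyl]-3-[3,5-dimethoxy-4-(triisopropylsilyloxy)phenyl]propane-1,2-diol, via aryllithium 9 (not isolated), via arylmagnesium bromide 10 (not isolated), via chloromagnesium alkoxide 11 (not isolated)
Conditions: 8, t-BuLi (2 equiv per 8), THF, −78 °C; MgBr2·OEt2, −78 to −40 °C; CuI (10 mol %); 5 pre-treated with i-PrMgCl (1.0 equiv), THF, −40 °C; then −40 to 0 °C; aq NH4Cl
Reagents that add atoms: none
Why: Bromine–lithium exchange, transmetalation to magnesium and CuI-catalysed opening of the 3-aryl-2,3-epoxy alkoxide at its benzylic carbon (SN2, inversion, directed by the magnesium alkoxide) should turn the (3S) oxirane carbon into the (S)-diarylmethine C1 while C2 keeps its oxygen and configuration.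

Step 9
Reactants: 12 (2R,3S)-3-[6-[(E)-3,3-dimethoxyprop-1-enyl]-2,4-dimethoxy-3-(triisopropylsilyloxy)phenyl]-3-[3,5-dimethoxy-4-(triisopropylsilyloxy)phenyl]propane-1,2-diol
Product: 13 (2R)-2-[(S)-[6-[(E)-3,3-dimethoxyprop-1-enyl]-2,4-dimethoxy-3-(triisopropylsilyloxy)phenyl][3,5-dimethoxy-4-(triisopropylsilyloxy)phenyl]methyl]oxirane
Conditions: NaH (2.5 equiv), N-tosylimidazole (1.05 equiv), THF, 0 °C to rt
Reagents that add atoms: none
Why: One-flask diol-to-epoxide conversion in which the primary alkoxide is sulfonylated selectively and the neighbouring secondary alkoxide displaces the tosylate (3-exo-tet), so C2 keeps its configuration.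

Step 10
Reactants: 13 (2R)-2-[(S)-[6-[(E)-3,3-dimethoxyprop-1-enyl]-2,4-dimethoxy-3-(triisopropylsilyloxy)phenyl][3,5-dimethoxy-4-(triisopropylsilyloxy)phenyl]methyl]oxirane
Product: 14 (E)-3-[2-[(S)-[3,5-dimethoxy-4-(triisopropylsilyloxy)phenyl][(2R)-oxiran-2-yl]methyl]-3,5-dimethoxy-4-(triisopropylsilyloxy)phenyl]prop-2-enal
Conditions: PPTS (10 mol %), acetone/H2O 10:1, rt
Reagents that add atoms: water, O
Why: Mild acid hydrolysis of the allylic dimethyl acetal, which should ionise far more readily than the oxirane opens, releases the (E)-enal.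

Step 11
Reactants: 14 (E)-3-[2-[(S)-[3,5-dimethoxy-4-(triisopropylsilyloxy)phenyl][(2R)-oxiran-2-yl]methyl]-3,5-dimethoxy-4-(triisopropylsilyloxy)phenyl]prop-2-enal
Product: 15 (E)-3-[4-hydroxy-2-[(S)-(4-hydroxy-3,5-dimethoxyphenyl)[(2R)-oxiran-2-yl]methyl]-3,5-dimethoxyphenyl]prop-2-enal
Conditions: n-Bu4NF (2.2 equiv), AcOH (2.2 equiv), THF, 0 °C to rt
Reagents that add atoms: none
Why: Fluoride cleavage of both aryl silyl ethers, buffered with acetic acid so that no free phenoxide meets the oxirane before the measured amount of base is added in step 12.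

Step 12
Reactants: 15 (E)-3-[4-hydroxy-2-[(S)-(4-hydroxy-3,5-dimethoxyphenyl)[(2R)-oxiran-2-yl]methyl]-3,5-dimethoxyphenyl]prop-2-enal
Product: 18 (3R,4S)-6-hydroxy-4-(4-hydroxy-3,5-dimethoxyphenyl)-3-(hydroxymethyl)-5,7-dimethoxy-3,4-dihydronaphthalene-2-carbaldehyde, via potassium phenoxide 16 (not isolated), via quinone methide 17 (not isolated)
Conditions: KOt-Bu (1.0 equiv), degassed t-BuOH, 0.005 M, 70 °C, argon; then AcOH (1.0 equiv)
Reagents that add atoms: none
Why: Proposed new method: one equivalent of base ionises the ring A phenol, whose charge is shared by O7, C4a, C3 and the formyl oxygen, so C3 reacts as the α-carbon of a phenylogous enolate, opens the oxirane at C2 in an SN2 fashion to the quinone methide 17, and the C3–H, now flanked by the formyl group and the quinone methide, is lost to restore ring A and the C4=C3 bond. The closest known reaction types are the phosphine-mediated Morita–Baylis–Hillman ring closure by epoxide opening, in which an external Lewis base plays the part taken here by the ring A phenoxide, and the α-carbon protonation of 4-hydroxycinnamate phenoxides that leads to quinone methides. Ring B closes in the 6-exo-tet mode, the breaking C2–O bond lying outside the new ring and the nucleophilic C4=C3 unit inside it. The new stereocentre C2 is set by inversion at the (R)-oxirane carbon and C1 is not touched, which should place the ring C aryl group and the CH2OH group trans. The step needs attack at C2 instead of the oxirane CH2 (six- against seven-membered ring), C- instead of O-alkylation (the phenoxide oxygen cannot reach the oxirane within the molecule and high dilution holds back the reaction between molecules) and ionisation of the ring A phenol only (it is the more acidic one, and the neutral ring C phenol cannot take part through its ipso carbon).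

**Compound list**

1 | syringaldehyde (4-hydroxy-3,5-dimethoxybenzaldehyde) | COc1cc(C=O)cc(OC)c1O | starting material
2 | 3,5-dimethoxy-4-(triisopropylsilyloxy)benzaldehyde | COc1cc(C=O)cc(OC)c1O[Si](C(C)C)(C(C)C)C(C)C | intermediate
3 | ethyl (E)-3-[3,5-dimethoxy-4-(triisopropylsilyloxy)phenyl]prop-2-enoate | CCOC(=O)/C=C/c1cc(OC)c(O[Si](C(C)C)(C(C)C)C(C)C)c(OC)c1 | intermediate
4 | (E)-3-[3,5-dimethoxy-4-(triisopropylsilyloxy)phenyl]prop-2-en-1-ol | OC/C=C/c1cc(OC)c(O[Si](C(C)C)(C(C)C)C(C)C)c(OC)c1 | intermediate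
5 | [(2S,3S)-3-[3,5-dimethoxy-4-(triisopropylsilyloxy)phenyl]oxiran-2-yl]methanol | OC[C@@H]1O[C@H]1c1cc(OC)c(O[Si](C(C)C)(C(C)C)C(C)C)c(OC)c1 | intermediate
6 | 2-bromo-3,5-dimethoxy-4-(triisopropylsilyloxy)benzaldehyde | COc1cc(C=O)c(Br)c(OC)c1O[Si](C(C)C)(C(C)C)C(C)C | intermediate
7 | (E)-3-[2-bromo-3,5-dimethoxy-4-(triisopropylsilyloxy)phenyl]prop-2-enal | COc1cc(/C=C/C=O)c(Br)c(OC)c1O[Si](C(C)C)(C(C)C)C(C)C | intermediate
8 | [3-bromo-4-[(E)-3,3-dimethoxyprop-1-enyl]-2,6-dimethoxyphenoxy]triisopropylsilane | COc1cc(/C=C/C(OC)OC)c(Br)c(OC)c1O[Si](C(C)C)(C(C)C)C(C)C | intermediate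
9 | [6-[(E)-3,3-dimethoxyprop-1-enyl]-2,4-dimethoxy-3-(triisopropylsilyloxy)phenyl]lithium | COc1cc(/C=C/C(OC)OC)c([Li])c(OC)c1O[Si](C(C)C)(C(C)C)C(C)C | intermediate
10 | [6-[(E)-3,3-dimethoxyprop-1-enyl]-2,4-dimethoxy-3-(triisopropylsilyloxy)phenyl]magnesium bromide | COc1cc(/C=C/C(OC)OC)c([Mg]Br)c(OC)c1O[Si](C(C)C)(C(C)C)C(C)C | intermediate
11 | chloromagnesium alkoxide of 5 | Cl[Mg]OC[C@@H]1O[C@H]1c1cc(OC)c(O[Si](C(C)C)(C(C)C)C(C)C)c(OC)c1 | intermediate
12 | (2R,3S)-3-[6-[(E)-3,3-dimethoxyprop-1-enyl]-2,4-dimethoxy-3-(triisopropylsilyloxy)phenyl]-3-[3,5-dimethoxy-4-(triisopropylsilyloxy)phenyl]propane-1,2-diol | COc1cc(cc(OC)c1O[Si](C(C)C)(C(C)C)C(C)C)[C@@H](c1c(OC)c(O[Si](C(C)C)(C(C)C)C(C)C)c(OC)cc1/C=C/C(OC)OC)[C@@H](O)CO | intermediate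
13 | (2R)-2-[(S)-[6-[(E)-3,3-dimethoxyprop-1-enyl]-2,4-dimethoxy-3-(triisopropylsilyloxy)phenyl][3,5-dimethoxy-4-(triisopropylsilyloxy)phenyl]methyl]oxirane | COc1cc(cc(OC)c1O[Si](C(C)C)(C(C)C)C(C)C)[C@@H](c1c(OC)c(O[Si](C(C)C)(C(C)C)C(C)C)c(OC)cc1/C=C/C(OC)OC)[C@@H]1CO1 | intermediate
14 | (E)-3-[2-[(S)-[3,5-dimethoxy-4-(triisopropylsilyloxy)phenyl][(2R)-oxiran-2-yl]methyl]-3,5-dimethoxy-4-(triisopropylsilyloxy)phenyl]prop-2-enal | COc1cc(cc(OC)c1O[Si](C(C)C)(C(C)C)C(C)C)[C@@H](c1c(OC)c(O[Si](C(C)C)(C(C)C)C(C)C)c(OC)cc1/C=C/C=O)[C@@H]1CO1 | intermediate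
15 | (E)-3-[4-hydroxy-2-[(S)-(4-hydroxy-3,5-dimethoxyphenyl)[(2R)-oxiran-2-yl]methyl]-3,5-dimethoxyphenyl]prop-2-enal | COc1cc(cc(OC)c1O)[C@@H](c1c(OC)c(O)c(OC)cc1/C=C/C=O)[C@@H]1CO1 | intermediate
16 | potassium salt of 15 at the ring A phenol | COc1cc(cc(OC)c1O)[C@@H](c1c(OC)c([O-])c(OC)cc1/C=C/C=O)[C@@H]1CO1.[K+] | intermediate
17 | quinone methide: ring B closed, H on C3, C4=C4a and C7=O in ring A, potassium alkoxide at the CH2O group; C1 and C2 as in 18, C3 of either configuration | COc1cc(cc(OC)c1O)[C@H]1C2=C(OC)C(=O)C(OC)=CC2=CC(C=O)[C@@H]1C[O-].[K+] | intermediate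
18 | (3R,4S)-6-hydroxy-4-(4-hydroxy-3,5-dimethoxyphenyl)-3-(hydroxymethyl)-5,7-dimethoxy-3,4-dihydronaphthalene-2-carbaldehyde; (1S,2R) in the labels of the plan | COc1cc([C@H]2c3c(cc(OC)c(O)c3OC)C=C(C=O)[C@@H]2CO)cc(OC)c1O | target

**Count and risks**

Total step count: 12. Longest linear sequence: 9 steps (1, 5, 6, 7, 8, 9, 10, 11, 12; the branch through steps 2 to 4 is equally long).

Steps most likely to fail:

1. Step 12. The delocalised phenoxide may be too weak a carbon nucleophile, so that the oxirane survives until O-alkylation between molecules or slow degradation of the enal takes over. The fallback uses known chemistry, sets out from 14 and comes back at 18. With both phenols still silylated, PMe3 (1 equiv) in t-BuOH at room temperature adds to C4 of the enal, the β-phosphonium enolate opens the oxirane at C2 (6-exo-tet, inversion), and loss of PMe3 restores C4=C3. This is the established phosphine-mediated Morita–Baylis–Hillman ring closure by epoxide opening and should give (3R,4S)-4-[3,5-dimethoxy-4-(triisopropylsilyloxy)phenyl]-3-(hydroxymethyl)-5,7-dimethoxy-6-(triisopropylsilyloxy)-3,4-dihydronaphthalene-2-carbaldehyde F1. n-Bu4NF/AcOH in THF then removes both silyl groups to give 18.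

2. Step 8. Transfer of the doubly ortho-substituted aryl group to the benzylic oxirane carbon may be slow, so that opening by halide, rearrangement of the oxirane to a carbonyl compound or attack at C2 compete and the configuration at C1 is eroded. The fallback sets out from 3 and 5 and comes back at 14; it makes the C1–C8a bond by a Friedel–Crafts reaction instead of an organometallic one. Ester 3 (in excess) and 5 are stirred in 1,1,1,3,3,3-hexafluoropropan-2-ol at room temperature; the ring position of 3 that is ortho and para to its methoxy groups should attack the activated benzylic oxirane carbon with inversion to give ethyl (E)-3-[2-[(1S,2R)-1-[3,5-dimethoxy-4-(triisopropylsilyloxy)phenyl]-2,3-dihydroxypropyl]-3,5-dimethoxy-4-(triisopropylsilyloxy)phenyl]prop-2-enoate F2. NaH and N-tosylimidazole, as in step 9, close the diol to ethyl (E)-3-[2-[(S)-[3,5-dimethoxy-4-(triisopropylsilyloxy)phenyl][(2R)-oxiran-2-yl]methyl]-3,5-dimethoxy-4-(triisopropylsilyloxy)phenyl]prop-2-enoate F3. i-Bu2AlH in CH2Cl2 at −78 °C reduces the ester to (E)-3-[2-[(S)-[3,5-dimethoxy-4-(triisopropylsilyloxy)phenyl][(2R)-oxiran-2-yl]methyl]-3,5-dimethoxy-4-(triisopropylsilyloxy)phenyl]prop-2-en-1-ol F4, and MnO2 in CH2Cl2 oxidises the allylic alcohol to 14.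

3. Step 6. The enal formed may be olefinated again by the same ylide (chain extension to the dienal) while the hindered, electron-rich aldehyde reacts slowly. The fallback sets out from 6 and comes back at 7; it extends the chain at the ester level, where a second olefination cannot occur. Ph3P=CHCO2Et in toluene at 80 °C should give ethyl (E)-3-[2-bromo-3,5-dimethoxy-4-(triisopropylsilyloxy)phenyl]prop-2-enoate F5, i-Bu2AlH at −78 °C gives (E)-3-[2-bromo-3,5-dimethoxy-4-(triisopropylsilyloxy)phenyl]prop-2-en-1-ol F6, and MnO2 in CH2Cl2 gives 7.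

**Further compounds**

F1 | step 12 | (3R,4S)-4-[3,5-dimethoxy-4-(triisopropylsilyloxy)phenyl]-3-(hydroxymethyl)-5,7-dimethoxy-6-(triisopropylsilyloxy)-3,4-dihydronaphthalene-2-carbaldehyde | COc1cc([C@H]2c3c(cc(OC)c(O[Si](C(C)C)(C(C)C)C(C)C)c3OC)C=C(C=O)[C@@H]2CO)cc(OC)c1O[Si](C(C)C)(C(C)C)C(C)C
F2 | step 8 | ethyl (E)-3-[2-[(1S,2R)-1-[3,5-dimethoxy-4-(triisopropylsilyloxy)phenyl]-2,3-dihydroxypropyl]-3,5-dimethoxy-4-(triisopropylsilyloxy)phenyl]prop-2-enoate | COc1cc(cc(OC)c1O[Si](C(C)C)(C(C)C)C(C)C)[C@@H](c1c(OC)c(O[Si](C(C)C)(C(C)C)C(C)C)c(OC)cc1/C=C/C(=O)OCC)[C@@H](O)CO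
F3 | step 8 | ethyl (E)-3-[2-[(S)-[3,5-dimethoxy-4-(triisopropylsilyloxy)phenyl][(2R)-oxiran-2-yl]methyl]-3,5-dimethoxy-4-(triisopropylsilyloxy)phenyl]prop-2-enoate | COc1cc(cc(OC)c1O[Si](C(C)C)(C(C)C)C(C)C)[C@@H](c1c(OC)c(O[Si](C(C)C)(C(C)C)C(C)C)c(OC)cc1/C=C/C(=O)OCC)[C@@H]1CO1
F4 | step 8 | (E)-3-[2-[(S)-[3,5-dimethoxy-4-(triisopropylsilyloxy)phenyl][(2R)-oxiran-2-yl]methyl]-3,5-dimethoxy-4-(triisopropylsilyloxy)phenyl]prop-2-en-1-ol | COc1cc(cc(OC)c1O[Si](C(C)C)(C(C)C)C(C)C)[C@@H](c1c(OC)c(O[Si](C(C)C)(C(C)C)C(C)C)c(OC)cc1/C=C/CO)[C@@H]1CO1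
F5 | step 6 | ethyl (E)-3-[2-bromo-3,5-dimethoxy-4-(triisopropylsilyloxy)phenyl]prop-2-enoate | CCOC(=O)/C=C/c1cc(OC)c(O[Si](C(C)C)(C(C)C)C(C)C)c(OC)c1Br
F6 | step 6 | (E)-3-[2-bromo-3,5-dimethoxy-4-(triisopropylsilyloxy)phenyl]prop-2-en-1-ol | OC/C=C/c1cc(OC)c(O[Si](C(C)C)(C(C)C)C(C)C)c(OC)c1Br
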